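Everything rests on cutting ring C of the flavanone at the aryl ether bond O1–C8a and, with it, at the neighbouring C4–C4a bond, so that ring A enters as 3,5-bis(benzyloxy)benzyne. The key step uses the fact that ring A carries O1 (on C8a) and the C4 carbonyl (on C4a) on adjacent carbons with the C5 oxygen beside C4a: this oxygen polarises the aryne, the C2 alkoxide adds at C8a, and the aryl anion closes ring C on the amide carbonyl, in one operation. The precursor is an open-chain anti-aldol Weinreb amide that already holds both stereocentres and the protected luteolin unit; selective 7''-O-sulfation and hydrogenolysis finish.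

Key step: step 11

Remark: locants without primes belong to the flavanone unit, doubly primed locants to the flavone (luteolin) unit; "Fl" stands for the protected flavon-8-yl group 5-(benzyloxy)-2-(2,2-diphenyl-1,3-benzodioxol-5-yl)-7-(methoxymethoxy)-4-oxo-4H-chromen-8-yl.
Assumption: the MgCl2-catalysed anti-aldol of the (R)-4-benzyl imide is taken to follow the chelated Z-enolate model (attack anti to the benzyl group), which leads to the (2S,3R) adduct.
Assumption: the target is wanted as the free hydrogen sulfate, and rotation about the C3–C8'' bond is slow but not a fixed stereo-axis.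

Step 1
Reactants: 1 3,5-bis(benzyloxy)phenol
Product: 2 2-bromo-3,5-bis(benzyloxy)phenol
Conditions: NBS (1.0 equiv), CH2Cl2, −78 °C
Reagents that add atoms: N-bromosuccinimide, O=C1CCC(=O)N1Br
Why: Electrophilic aromatic bromination of the phloroglucinol-type ring should stop at the monobromide at −78 °C and favour C2, ortho to the free hydroxyl and less crowded than C4 between the two benzyloxy groups, which places bromine where the silyl group is needed.

Step 2
Reactants: 2 2-bromo-3,5-bis(benzyloxy)phenol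
Product: 5 3,5-bis(benzyloxy)-2-(trimethylsilyl)phenyl trifluoromethanesulfonate, via aryl silyl ether 3 (not isolated), via lithium phenoxide 4 (not isolated)
Conditions: HMDS, THF, 65 °C, then concentrate; n-BuLi, THF, −100 °C; Tf2O, −100 °C to rt
Reagents that add atoms: hexamethyldisilazane, C[Si](C)(C)N[Si](C)(C)C; trifluoromethanesulfonic anhydride, O=S(=O)(OS(=O)(=O)C(F)(F)F)C(F)(F)F
Why: O-silylation followed by bromine–lithium exchange, 1,3 oxygen-to-carbon silyl shift (retro-Brook rearrangement) and O-triflation of the resulting phenoxide is the standard one-flask passage from an o-bromophenol to an o-(trimethylsilyl)aryl triflate.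

Step 3
Reactants: 6 luteolin
Product: 7 3',4'-O-(diphenylmethylene)luteolin
Conditions: Ph2CCl2 (1.5 equiv), diphenyl ether, 175 °C
Reagents that add atoms: dichlorodiphenylmethane, ClC(Cl)(c1ccccc1)c1ccccc1
Why: Ketalisation with dichlorodiphenylmethane should engage only the 3',4'-catechol, the one pair of hydroxyls able to close a five-membered 1,3-dioxole, and gives a protecting group that later falls to the same hydrogenolysis as the benzyl ethers.

Step 4
Reactants: 7 3',4'-O-(diphenylmethylene)luteolin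
Product: 9 7-O-allyl-5-O-benzyl-3',4'-O-(diphenylmethylene)luteolin, via allyl ether 8 (not isolated)
Conditions: allyl bromide (1.0 equiv), K2CO3, DMF, rt; then BnBr (1.5 equiv), K2CO3, Bu4NI (cat.), 70 °C
Reagents that add atoms: allyl bromide, C=CCBr; benzyl bromide, BrCc1ccccc1
Why: Two-stage Williamson etherification: the acidic 7-OH is allylated at room temperature while the 5-OH, held in a hydrogen bond to the C4 carbonyl, waits for the forcing benzylation.

Step 5
Reactants: 9 7-O-allyl-5-O-benzyl-3',4'-O-(diphenylmethylene)luteolin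
Product: 10 8-C-allyl-5-O-benzyl-3',4'-O-(diphenylmethylene)luteolin (7-OH free)
Conditions: N,N-diethylaniline, 200 °C, sealed tube, argon
Reagents that add atoms: none
Why: The aromatic Claisen rearrangement ([3,3]-sigmatropic shift, then tautomerisation) of a 7-allyloxychromone should deliver the allyl group to C8, the ortho carbon joined to C7 by the bond of higher double-bond character, and it leaves O7 as the only free phenol.

Step 6
Reactants: 10 8-C-allyl-5-O-benzyl-3',4'-O-(diphenylmethylene)luteolin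
Product: 11 8-C-allyl-5-O-benzyl-7-O-(methoxymethyl)-3',4'-O-(diphenylmethylene)luteolin
Conditions: MOMCl, i-Pr2NEt, CH2Cl2, 0 °C to rt
Reagents that add atoms: chloromethyl methyl ether, COCCl
Why: Alkylation of the phenol with chloromethyl methyl ether gives an acetal that is orthogonal to the benzyl ethers and the ketal and so marks O7 as the later sulfation site.

Step 7
Reactants: 11 8-C-allyl-5-O-benzyl-7-O-(methoxymethyl)-3',4'-O-(diphenylmethylene)luteolin
Product: 14 Fl-acetic acid, via diol 12 (not isolated), via aldehyde 13 (not isolated)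
Conditions: OsO4 (2 mol%), NaIO4 (4 equiv), 2,6-lutidine, dioxane/H2O, rt; then NaClO2, NaH2PO4, 2-methyl-2-butene, t-BuOH/H2O, 0 °C to rt
Reagents that add atoms: sodium periodate, [Na+].[O-]I(=O)(=O)=O; sodium chlorite, [Na+].[O-]Cl=O
Why: Lemieux–Johnson cleavage of the terminal alkene (OsO4 dihydroxylation, periodate scission) and Pinnick oxidation of the arylacetaldehyde in the same flask should give the acid, the electron-poor flavone C2=C3 bond being dihydroxylated far more slowly than the monosubstituted alkene.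

Step 8
Reactants: 14 Fl-acetic acid; 15 (R)-4-benzyloxazolidin-2-one
Product: 17 (R)-4-benzyl-3-(Fl-acetyl)oxazolidin-2-one, via mixed anhydride 16 (not isolated)
Conditions: PivCl, Et3N, THF, −20 °C; then 15, LiCl, −20 °C to rt
Reagents that add atoms: none
Why: N-Acylation of the oxazolidinone through the mixed pivalic anhydride under LiCl/Et3N activation should be regioselective because the tert-butyl group shields the pivaloyl carbonyl.

Step 9
Reactants: 17 (R)-4-benzyl-3-(Fl-acetyl)oxazolidin-2-one; 18 4-(benzyloxy)benzaldehyde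
Product: 20 (R)-4-benzyl-3-[(2S,3R)-3-(4-benzyloxyphenyl)-2-Fl-3-hydroxypropanoyl]oxazolidin-2-one, via silyl ether 19 (not isolated)
Conditions: MgCl2 (0.2 equiv), Et3N (2 equiv), TMSCl (1.5 equiv), EtOAc, rt; then PPTS, MeOH, 0 °C
Reagents that add atoms: none
Why: Evans MgCl2-catalysed direct anti-aldol reaction: soft enolisation gives the magnesium-chelated Z-enolate, the aldehyde adds through a boat-like transition state on the face opposite the benzyl group of the auxiliary, which sets C2 as S and C3 as R (anti), and silylation of the aldolate by TMSCl makes the addition irreversible and turns the metal over.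

Step 10
Reactants: 20 (R)-4-benzyl-3-[(2S,3R)-3-(4-benzyloxyphenyl)-2-Fl-3-hydroxypropanoyl]oxazolidin-2-one
Product: 21 (2S,3R)-3-(4-benzyloxyphenyl)-2-Fl-3-hydroxy-N-methoxy-N-methylpropanamide
Conditions: MeNHOMe·HCl (3 equiv), AlMe3 (3 equiv), CH2Cl2, −15 to 0 °C
Reagents that add atoms: N,O-dimethylhydroxylamine hydrochloride, CNOC.Cl
Why: Weinreb amide formation by aluminium amide transamidation, steered to the exocyclic carbonyl by the aluminium alkoxide of the free β-hydroxyl, should release the auxiliary without touching either stereocentre and installs an acyl donor whose enolate is a poor leaving group for retro-aldol.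

Step 11
Reactants: 21 (2S,3R)-3-(4-benzyloxyphenyl)-2-Fl-3-hydroxy-N-methoxy-N-methylpropanamide; 5 3,5-bis(benzyloxy)-2-(trimethylsilyl)phenyl trifluoromethanesulfonate
Product: 25 (2R,3S)-5,7-bis(benzyloxy)-2-(4-benzyloxyphenyl)-3-Fl-chroman-4-one, via sodium alkoxide 22 (not isolated), via aryne 23 (not isolated), via hemiaminal salt 24 (not isolated)
Conditions: NaH (1.05 equiv), THF, 0 °C; then 5 (1.5 equiv), CsF (3 equiv), 18-crown-6, THF, −20 °C to rt; AcOH, −20 °C
Reagents that add atoms: none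
Why: Proposed new method: fluoride unmasks 3,5-bis(benzyloxy)benzyne 23 from 5 in the presence of the sodium alkoxide 22, whose oxygen (O1) adds to aryne carbon C1 (the future C8a) to make the O1–C8a bond, and the aryl anion formed at C2 (the future C4a) then attacks the Weinreb carbonyl (the future C4) in a 6-exo-trig closure of ring C to give the chelated hemiaminal salt 24, which releases the ketone only on the acetic acid quench. The closest known reaction types are the aryne annulation of salicylate esters to xanthones (phenoxide addition, then intramolecular acyl capture) and the acyl-alkylation of arynes by β-ketoesters; an aliphatic β-oxido amide has not served in this role, hence the label. No new stereocentre survives the step: C2 keeps its configuration because its C–O bond is never broken, and C3 is carried over from the aldol, sits trans to the C2 aryl group (the thermodynamic arrangement) and is shielded from base while C4 stays a hemiaminal. The step needs regioselective addition to the aryne, and this is secured by the benzyloxy group beside the triple bond (the future C5–O), whose inductive pull and distortion of the aryne send the nucleophile to the remote carbon and the carbanion next to the oxygen, the weak opposing bias of the second benzyloxy group (the future C7–O) being too small to matter. It also needs O-arylation to outrun retro-aldol and acyl capture to outrun protonation of the aryl anion, which the poorly stabilised amide enolate, the aprotic medium and the six-membered geometry of the acyl transfer should secure.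

Step 12
Reactants: 25 (2R,3S)-5,7-bis(benzyloxy)-2-(4-benzyloxyphenyl)-3-Fl-chroman-4-one
Product: 26 (2R,3S)-5,7-bis(benzyloxy)-2-(4-benzyloxyphenyl)-3-[5-(benzyloxy)-2-(2,2-diphenyl-1,3-benzodioxol-5-yl)-7-hydroxy-4-oxo-4H-chromen-8-yl]chroman-4-one
Conditions: ZnBr2 (1 equiv), n-PrSH (2 equiv), CH2Cl2, 0 °C
Reagents that add atoms: none
Why: ZnBr2-assisted thiolysis of the methoxymethyl acetal should unveil the 7''-phenol within minutes at 0 °C, conditions too mild to touch the benzyl ethers, the diphenylmethylene ketal or the flavanone.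

Step 13
Reactants: 26 the 7''-phenol
Product: 28 sodium 7''-O-sulfate of 26, via pyridinium sulfate 27 (not isolated)
Conditions: SO3·pyridine (5 equiv), DMF, rt; then aq NaHCO3
Reagents that add atoms: sulfur trioxide pyridine complex, [O-]S(=O)(=O)[n+]1ccccc1; sodium hydrogen carbonate, [Na+].OC([O-])=O
Why: O-Sulfation with the sulfur trioxide pyridine complex can only occur at the single free phenol (O7''), and exchange to the sodium salt gives a sulfate monoester that is stable to the neutral hydrogenolysis that follows.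

Step 14
Reactants: 28 sodium 7''-O-sulfate of 26
Product: 30 (2R,3S)-3-[2-(3,4-dihydroxyphenyl)-5-hydroxy-4-oxo-7-(sulfooxy)-4H-chromen-8-yl]-5,7-dihydroxy-2-(4-hydroxyphenyl)chroman-4-one, via sodium salt 29 (not isolated)
Conditions: H2 (1 atm), Pd(OH)2/C, THF/MeOH, rt; filter; then HCl (1.0 equiv), H2O, 0 °C, C18 desalting, lyophilise
Reagents that add atoms: none
Why: Palladium-catalysed hydrogenolysis should cleave the four benzyl ethers and the benzylic C–O bonds of the diphenylmethylene ketal while the aryl sulfate salt, the flavone double bond and both stereocentres persist, and one equivalent of acid then gives the hydrogen sulfate form.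

Compound list
1 | 3,5-bis(benzyloxy)phenol | Oc1cc(OCc2ccccc2)cc(OCc2ccccc2)c1 | starting material
2 | 2-bromo-3,5-bis(benzyloxy)phenol | Oc1cc(OCc2ccccc2)cc(OCc2ccccc2)c1Br | intermediate
3 | [2-bromo-3,5-bis(benzyloxy)phenoxy]trimethylsilane | C[Si](C)(C)Oc1cc(OCc2ccccc2)cc(OCc2ccccc2)c1Br | intermediate
4 | lithium 3,5-bis(benzyloxy)-2-(trimethylsilyl)phenoxide | [Li+].[O-]c1cc(OCc2ccccc2)cc(OCc2ccccc2)c1[Si](C)(C)C | intermediate
5 | 3,5-bis(benzyloxy)-2-(trimethylsilyl)phenyl trifluoromethanesulfonate | C[Si](C)(C)c1c(OS(=O)(=O)C(F)(F)F)cc(OCc2ccccc2)cc1OCc1ccccc1 | intermediate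
6 | luteolin | O=c1cc(-c2ccc(O)c(O)c2)oc2cc(O)cc(O)c12 | starting material
7 | 3',4'-O-(diphenylmethylene)luteolin: 2-(2,2-diphenyl-1,3-benzodioxol-5-yl)-5,7-dihydroxy-4H-chromen-4-one | O=c1cc(-c2ccc3OC(c4ccccc4)(c4ccccc4)Oc3c2)oc2cc(O)cc(O)c12 | intermediate
8 | 7-(allyloxy)-2-(2,2-diphenyl-1,3-benzodioxol-5-yl)-5-hydroxy-4H-chromen-4-one | O=c1cc(-c2ccc3OC(c4ccccc4)(c4ccccc4)Oc3c2)oc2cc(OCC=C)cc(O)c12 | intermediate
9 | 7-(allyloxy)-5-(benzyloxy)-2-(2,2-diphenyl-1,3-benzodioxol-5-yl)-4H-chromen-4-one | O=c1cc(-c2ccc3OC(c4ccccc4)(c4ccccc4)Oc3c2)oc2cc(OCC=C)cc(OCc3ccccc3)c12 | intermediate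
10 | 8-allyl-5-(benzyloxy)-2-(2,2-diphenyl-1,3-benzodioxol-5-yl)-7-hydroxy-4H-chromen-4-one | O=c1cc(-c2ccc3OC(c4ccccc4)(c4ccccc4)Oc3c2)oc2c(CC=C)c(O)cc(OCc3ccccc3)c12 | intermediate
11 | 8-allyl-5-(benzyloxy)-2-(2,2-diphenyl-1,3-benzodioxol-5-yl)-7-(methoxymethoxy)-4H-chromen-4-one | O=c1cc(-c2ccc3OC(c4ccccc4)(c4ccccc4)Oc3c2)oc2c(CC=C)c(OCOC)cc(OCc3ccccc3)c12 | intermediate
12 | 3-Fl-propane-1,2-diol (both carbinol epimers) | O=c1cc(-c2ccc3OC(c4ccccc4)(c4ccccc4)Oc3c2)oc2c(CC(O)CO)c(OCOC)cc(OCc3ccccc3)c12 | intermediate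
13 | Fl-acetaldehyde | O=c1cc(-c2ccc3OC(c4ccccc4)(c4ccccc4)Oc3c2)oc2c(CC=O)c(OCOC)cc(OCc3ccccc3)c12 | intermediate
14 | Fl-acetic acid: [5-(benzyloxy)-2-(2,2-diphenyl-1,3-benzodioxol-5-yl)-7-(methoxymethoxy)-4-oxo-4H-chromen-8-yl]acetic acid | O=c1cc(-c2ccc3OC(c4ccccc4)(c4ccccc4)Oc3c2)oc2c(CC(=O)O)c(OCOC)cc(OCc3ccccc3)c12 | intermediate
15 | (R)-4-benzyloxazolidin-2-one | O=C1OC[C@@H](Cc2ccccc2)N1 | starting material
16 | Fl-acetic pivalic anhydride | O=c1cc(-c2ccc3OC(c4ccccc4)(c4ccccc4)Oc3c2)oc2c(CC(=O)OC(=O)C(C)(C)C)c(OCOC)cc(OCc3ccccc3)c12 | intermediate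
17 | (R)-4-benzyl-3-(Fl-acetyl)oxazolidin-2-one | O=c1cc(-c2ccc3OC(c4ccccc4)(c4ccccc4)Oc3c2)oc2c(CC(=O)N3[C@H](Cc4ccccc4)COC3=O)c(OCOC)cc(OCc3ccccc3)c12 | intermediate
18 | 4-(benzyloxy)benzaldehyde | O=Cc1ccc(OCc2ccccc2)cc1 | starting material
19 | (R)-4-benzyl-3-[(2S,3R)-3-(4-benzyloxyphenyl)-2-Fl-3-(trimethylsilyloxy)propanoyl]oxazolidin-2-one | O=C(N1[C@H](Cc2ccccc2)COC1=O)[C@@H](c1c(OCOC)cc(OCc2ccccc2)c2c(=O)cc(-c3ccc4OC(c5ccccc5)(c5ccccc5)Oc4c3)oc12)[C@@H](O[Si](C)(C)C)c1ccc(OCc2ccccc2)cc1 | intermediate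
20 | (R)-4-benzyl-3-[(2S,3R)-3-(4-benzyloxyphenyl)-2-Fl-3-hydroxypropanoyl]oxazolidin-2-one | O=C(N1[C@H](Cc2ccccc2)COC1=O)[C@@H](c1c(OCOC)cc(OCc2ccccc2)c2c(=O)cc(-c3ccc4OC(c5ccccc5)(c5ccccc5)Oc4c3)oc12)[C@@H](O)c1ccc(OCc2ccccc2)cc1 | intermediate
21 | (2S,3R)-3-(4-benzyloxyphenyl)-2-Fl-3-hydroxy-N-methoxy-N-methylpropanamide | CON(C)C(=O)[C@@H](c1c(OCOC)cc(OCc2ccccc2)c2c(=O)cc(-c3ccc4OC(c5ccccc5)(c5ccccc5)Oc4c3)oc12)[C@@H](O)c1ccc(OCc2ccccc2)cc1 | intermediate
22 | sodium alkoxide of 21 | [Na+].CON(C)C(=O)[C@@H](c1c(OCOC)cc(OCc2ccccc2)c2c(=O)cc(-c3ccc4OC(c5ccccc5)(c5ccccc5)Oc4c3)oc12)[C@@H]([O-])c1ccc(OCc2ccccc2)cc1 | intermediate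
23 | 3,5-bis(benzyloxy)benzyne (1,2-didehydro-3,5-bis(benzyloxy)benzene) | C1#CC(OCc2ccccc2)=CC(OCc2ccccc2)=C1 | intermediate
24 | sodium (2R,3S)-5,7-bis(benzyloxy)-2-(4-benzyloxyphenyl)-3-Fl-4-[methoxy(methyl)amino]chroman-4-olate (C4 undefined) | [Na+].[O-]C1(N(C)OC)c2c(OCc3ccccc3)cc(OCc3ccccc3)cc2O[C@@H](c2ccc(OCc3ccccc3)cc2)[C@@H]1c1c(OCOC)cc(OCc2ccccc2)c2c(=O)cc(-c3ccc4OC(c5ccccc5)(c5ccccc5)Oc4c3)oc12 | intermediate
25 | (2R,3S)-5,7-bis(benzyloxy)-2-(4-benzyloxyphenyl)-3-Fl-chroman-4-one | O=C1c2c(OCc3ccccc3)cc(OCc3ccccc3)cc2O[C@@H](c2ccc(OCc3ccccc3)cc2)[C@@H]1c1c(OCOC)cc(OCc2ccccc2)c2c(=O)cc(-c3ccc4OC(c5ccccc5)(c5ccccc5)Oc4c3)oc12 | intermediate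
26 | (2R,3S)-5,7-bis(benzyloxy)-2-(4-benzyloxyphenyl)-3-[5-(benzyloxy)-2-(2,2-diphenyl-1,3-benzodioxol-5-yl)-7-hydroxy-4-oxo-4H-chromen-8-yl]chroman-4-one | O=C1c2c(OCc3ccccc3)cc(OCc3ccccc3)cc2O[C@@H](c2ccc(OCc3ccccc3)cc2)[C@@H]1c1c(O)cc(OCc2ccccc2)c2c(=O)cc(-c3ccc4OC(c5ccccc5)(c5ccccc5)Oc4c3)oc12 | intermediate
27 | pyridinium 7''-O-sulfate of 26 | O=C1c2c(OCc3ccccc3)cc(OCc3ccccc3)cc2O[C@@H](c2ccc(OCc3ccccc3)cc2)[C@@H]1c1c(OS(=O)(=O)[O-])cc(OCc2ccccc2)c2c(=O)cc(-c3ccc4OC(c5ccccc5)(c5ccccc5)Oc4c3)oc12.c1cc[nH+]cc1 | intermediate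
28 | sodium 7''-O-sulfate of 26 | O=C1c2c(OCc3ccccc3)cc(OCc3ccccc3)cc2O[C@@H](c2ccc(OCc3ccccc3)cc2)[C@@H]1c1c(OS(=O)(=O)[O-])cc(OCc2ccccc2)c2c(=O)cc(-c3ccc4OC(c5ccccc5)(c5ccccc5)Oc4c3)oc12.[Na+] | intermediate
29 | sodium salt of 30 | O=C1c2c(O)cc(O)cc2O[C@@H](c2ccc(O)cc2)[C@@H]1c1c(OS(=O)(=O)[O-])cc(O)c2c(=O)cc(-c3ccc(O)c(O)c3)oc12.[Na+] | intermediate
30 | (2R,3S)-3-[2-(3,4-dihydroxyphenyl)-5-hydroxy-4-oxo-7-(sulfooxy)-4H-chromen-8-yl]-5,7-dihydroxy-2-(4-hydroxyphenyl)chroman-4-one | O=C1c2c(O)cc(O)cc2O[C@@H](c2ccc(O)cc2)[C@@H]1c1c(OS(=O)(=O)O)cc(O)c2c(=O)cc(-c3ccc(O)c(O)c3)oc12 | target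

Total step count: 14 (two for the aryne precursor, twelve from luteolin). Longest linear sequence: 12 steps (steps 3 to 14).

Steps most likely to fail

Step 11. The alkoxide may fragment by retro-aldol before it meets the aryne, or the aryl anion may be protonated (by the acidic C–H next to the amide or by adventitious water) before it reaches the amide carbonyl, which would leave an uncyclised aryl ether. The fallback uses known chemistry and sets out from 21. 2,4,6-Trifluorophenyllithium F1 (from 1,3,5-trifluorobenzene and n-BuLi, THF, −78 °C, 2.5 equiv) adds to the Weinreb amide to give the (2S,3R) 2,4,6-trifluorophenyl ketone F2. K2CO3 in DMF then closes ring C by intramolecular nucleophilic aromatic substitution of the β-hydroxyl on an ortho fluorine (the same O1–C8a bond) to give the 5,7-difluoroflavanone F3. The two remaining fluorines, ortho and para to the ketone, are exchanged with sodium benzyloxide (BnOH, NaH, THF/DMF, 0 °C to rt), and the route is rejoined at 25.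

Step 9. Enolisation or addition may be sluggish, or facial and anti/syn selectivity may be poor, because the enolate carries an aryl group with two ortho substituents. The fallback sets out from 17. The dibutylboron enolate (Bu2BOTf, i-Pr2NEt, CH2Cl2, −78 °C) adds to 18 in an Evans syn-aldol reaction to give the (2R,3R) syn adduct F4, which has the correct carbinol configuration. Transamidation as in step 10 gives the syn Weinreb amide F5, and annulation as in step 11 gives the cis-flavanone F6. Epimerisation of the acidic C3–H with DBU in CH2Cl2 to the thermodynamically preferred trans isomer rejoins the route at 25.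

Step 14. Hydrogenolysis may over-reduce the molecule (cleavage of the benzylic C2–O1 bond of the flavanone, saturation of the flavone C2''=C3'' bond), the ketal may be cleaved too slowly, or the sulfate may be lost during the acid exchange. The fallback sets out from 26. 2,2,2-Trichloroethyl chlorosulfate with Et3N and DMAP in THF gives the neutral trichloroethyl sulfate diester F7. BCl3 with pentamethylbenzene in CH2Cl2 at −78 °C removes the benzyl ethers and the ketal without hydrogen to give the hexaphenol F8. Zn dust and HCO2NH4 in MeOH then unmask the sulfate monoester, and acidification as in step 14 gives 30.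

Further compounds
F1 | step 11 | 2,4,6-trifluorophenyllithium | [Li]c1c(F)cc(F)cc1F
F2 | step 11 | (2S,3R)-3-(4-benzyloxyphenyl)-2-Fl-3-hydroxy-1-(2,4,6-trifluorophenyl)propan-1-one | O=C(c1c(F)cc(F)cc1F)[C@@H](c1c(OCOC)cc(OCc2ccccc2)c2c(=O)cc(-c3ccc4OC(c5ccccc5)(c5ccccc5)Oc4c3)oc12)[C@@H](O)c1ccc(OCc2ccccc2)cc1
F3 | step 11 | (2R,3S)-2-(4-benzyloxyphenyl)-5,7-difluoro-3-Fl-chroman-4-one | O=C1c2c(F)cc(F)cc2O[C@@H](c2ccc(OCc3ccccc3)cc2)[C@@H]1c1c(OCOC)cc(OCc2ccccc2)c2c(=O)cc(-c3ccc4OC(c5ccccc5)(c5ccccc5)Oc4c3)oc12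
F4 | step 9 | (R)-4-benzyl-3-[(2R,3R)-3-(4-benzyloxyphenyl)-2-Fl-3-hydroxypropanoyl]oxazolidin-2-one | O=C(N1[C@H](Cc2ccccc2)COC1=O)[C@H](c1c(OCOC)cc(OCc2ccccc2)c2c(=O)cc(-c3ccc4OC(c5ccccc5)(c5ccccc5)Oc4c3)oc12)[C@@H](O)c1ccc(OCc2ccccc2)cc1
F5 | step 9 | (2R,3R)-3-(4-benzyloxyphenyl)-2-Fl-3-hydroxy-N-methoxy-N-methylpropanamide | CON(C)C(=O)[C@H](c1c(OCOC)cc(OCc2ccccc2)c2c(=O)cc(-c3ccc4OC(c5ccccc5)(c5ccccc5)Oc4c3)oc12)[C@@H](O)c1ccc(OCc2ccccc2)cc1
F6 | step 9 | (2R,3R)-5,7-bis(benzyloxy)-2-(4-benzyloxyphenyl)-3-Fl-chroman-4-one | O=C1c2c(OCc3ccccc3)cc(OCc3ccccc3)cc2O[C@@H](c2ccc(OCc3ccccc3)cc2)[C@H]1c1c(OCOC)cc(OCc2ccccc2)c2c(=O)cc(-c3ccc4OC(c5ccccc5)(c5ccccc5)Oc4c3)oc12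
F7 | step 14 | 2,2,2-trichloroethyl sulfate diester of 26 at O7'' | O=C1c2c(OCc3ccccc3)cc(OCc3ccccc3)cc2O[C@@H](c2ccc(OCc3ccccc3)cc2)[C@@H]1c1c(OS(=O)(=O)OCC(Cl)(Cl)Cl)cc(OCc2ccccc2)c2c(=O)cc(-c3ccc4OC(c5ccccc5)(c5ccccc5)Oc4c3)oc12
F8 | step 14 | 2,2,2-trichloroethyl ester of 30 (all phenols free) | O=C1c2c(O)cc(O)cc2O[C@@H](c2ccc(O)cc2)[C@@H]1c1c(OS(=O)(=O)OCC(Cl)(Cl)Cl)cc(O)c2c(=O)cc(-c3ccc(O)c(O)c3)oc12
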